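1. At 15 min you read cedar, birch and maple, which differ in their loading of free catalyst. Noon and autumn are the runs so far.

in all of them: substrate 0.010 M
- noon: coupling partner 0.80 equiv; free catalyst 0.24 mol%; run made earlier
- autumn: coupling partner 0.80 equiv; free catalyst 0.77 mol%; run made earlier
- cedar: coupling partner 0.800 equiv; free catalyst 0.4 mol%; time 15 min
- birch: coupling partner 0.800 equiv; free catalyst 0.6 mol%; time 15 min
- maple: coupling partner 0.800 equiv; free catalyst 1 mol%; time 15 min

- noon (time / min: target / %, substrate / %): 0.667: 1.2, 98.4; 2.00: 4.9, 95.7; 4.00: 6.1, 91.9; 5.00: 6.7, 94.7; 8.00: 10.6, 86.7
- autumn (time / min: target / %, substrate / %): 0.667: 3.2, 97.1; 2.00: 9.0, 89.9; 4.00: 17.2, 78.6; 5.00: 19.8, 73.8; 8.00: 33.2, 58.5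

(scatter of a reading: 1 percentage point)

- what was read earlier has a scatter of 1 percentage point, one standard deviation
- "hardly changes" means that all values lie within two and a half points (for a concentration: within two and a half percent of the largest)

- amount of target at the end, in percent of the substrate charged for cedar, birch, maple, in this order
- the course of these numbers from the first flask to the last (rises, then falls / falls, then rises / rises all the way / hardly changes / falls all the way)

2. Carry one number: the turnover frequency, target formed per catalyst charged per minute 5.39 min⁻¹, read from autumn at 8.00 min. Autumn at 4.00 min reads 5.58 min⁻¹, and noon at 8.00 min reads 5.52 min⁻¹, a looser reading because its target is smaller than autumn's. Within the scatter, the number holds across time and loading, so I freeze it.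

3. What is in the flask: substrate, coupling partner, catalyst and growing target, plus something else. In autumn at 8.00 min, substrate and target fall 8.3 percentage points short of the charge.

4. What you will find, by my reckoning: cedar 32.3% and birch 48.5%.

5. Leave maple's reading time alone. Its straight line gives 80.8%, more than the 0.800 equiv of coupling partner allows at one target per coupling partner, and on paper the line reaches that limit at 14.8 min, earlier than 15 min. So I treat that limit as maple's ceiling and commit to a rising row.

6. The forecast gives 33%, 49% and 74%, and rises all the way. Its maple figure sits below my ceiling: “Some late slowing is likely”.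

7. The flasks give 30.0%, 45.8% and 70.8%; the course is rises all the way. In maple at 15.0 min, the coupling partner, the limiting reagent there, stands at 0.707% of its charge.

    substrate + catalyst intermediate B → catalyst intermediate C (k = 1.13 × 10⁵ L mol⁻¹ min⁻¹)
    catalyst intermediate C → catalyst intermediate D (k = 22.5 min⁻¹)
    substrate → decomposition product (k = 1.11 × 10⁻⁴ min⁻¹)
    catalyst intermediate D → by-product + catalyst intermediate E (k = 17.7 min⁻¹)
    substrate + target → side product (k = 3.89 L mol⁻¹ min⁻¹)
    catalyst intermediate E → free catalyst + target (k = 19.5 min⁻¹)
    coupling partner + free catalyst → catalyst intermediate A (k = 18500 L mol⁻¹ min⁻¹)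
    catalyst intermediate A ⇌ catalyst intermediate B (K = 7.80, k = 1330 min⁻¹)

8. Frozen turnover gives 32.3% for cedar at 15 min, where the flask holds 30.0%. For maple at 7.50 min it gives 40.4%, and maple held 41.2%.

The earlier runs and the new flask were generated by integration with made-up constants, and the scatter is random.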